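**Plan**
Retrosynthetic cuts: C13=C14 (olefination of a methyl ketone), C11=C12 (olefination of a C11 aldehyde), C8=C17 (methylenation of an 8-ketone), then both rings at once through C5–C10 and C8–C9, and last C6–C7, C3–C4 and C10–C1 of the open chain.
Enabling feature: ring B holds the quaternary C10 (angular methyl) between C9 and C5, so it is a masked cyclohexene made from a C9=C10 E-enoate (C11 as ester) and a C5=C6–C7=C8 silyloxydiene whose oxygen becomes the C8 carbonyl; C1–C4 of ring A is the tether.
Forward order: C10–C1 (carbocupration), C3–C4 (tert-prenylation), C6–C7 (Wittig) and silyl dienol ether formation give the acyclic triene; one intramolecular Diels–Alder reaction closes rings A and B together; the side chain is then grown C11→C13→C15 and C8 is methylenated.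
Stereochemistry: C3 from a catalyst-controlled aldehyde tert-prenylation; C9/C10 from the E-enoate geometry; C5 (trans fusion) from the ester-endo, tether-anti transition state; the absolute sense is relayed from C3 (equatorial OBn on the chair-like tether); 13E from the HWE reaction; C8 of the adduct is later erased.

Key step: step 9

Assumption: in the iridium-catalysed tert-prenylation the (S)-SEGPHOS catalyst is taken to deliver the prenyl unit to the Re face of the aldehyde (6S alcohol); should the sense be the opposite, the (R)-ligand is used and nothing else changes.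

**Route**

Step 1
Reactants: 1 [2-(1,3-dioxolan-2-yl)ethyl]magnesium bromide; 2 methyl but-2-ynoate
Product: 4 methyl (2E)-5-(1,3-dioxolan-2-yl)-3-methylpent-2-enoate, via alkenylcopper adduct 3 (not isolated)
Conditions: 1, CuBr·SMe2 (1:1), THF, −40 °C; then 2, −78 °C; sat. aq. NH4Cl at −78 °C
Reagents that add atoms: none
Why: syn-Carbocupration of the 2-ynoate by the Grignard-derived organocopper (conjugate addition) places the new chain cis to copper, and cold protonolysis of alkenylcopper 3 with retention should deliver the 2E enoate that later fixes the C9/C10 relationship.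

Step 2
Reactants: 4 methyl (2E)-5-(1,3-dioxolan-2-yl)-3-methylpent-2-enoate
Product: 5 methyl (2E)-3-methyl-6-oxohex-2-enoate
Conditions: 1 M aq. HCl, THF, rt
Reagents that add atoms: water, O
Why: Acid-catalysed acetal hydrolysis frees the aldehyde, while the conjugated methyl ester and its E geometry are untouched by dilute aqueous acid at room temperature.

Step 3
Reactants: 5 methyl (2E)-3-methyl-6-oxohex-2-enoate; 6 3-methylbuta-1,2-diene
Product: 7 methyl (2E,6S)-6-hydroxy-3,7,7-trimethylnona-2,8-dienoate
Conditions: 6 (excess), π-allyl iridium C,O-benzoate catalyst of (S)-SEGPHOS (5 mol %), i-PrOH (2 equiv), PhMe, 40 °C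
Reagents that add atoms: none
Why: Krische iridium-catalysed transfer-hydrogenative tert-prenylation, in which hydrometalation of the allene gives a 1,1-dimethyl-π-allyl iridium species that adds through its substituted terminus in a closed chair transition state, the chiral ligand selecting the Re face of the aldehyde so that the carbinol (labdane C3) is formed as 6S next to the new quaternary carbon while the conjugated ester is inert.

Step 4
Reactants: 7 methyl (2E,6S)-6-hydroxy-3,7,7-trimethylnona-2,8-dienoate
Product: 8 methyl (2E,6S)-6-(benzyloxy)-3,7,7-trimethylnona-2,8-dienoate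
Conditions: 2-benzyloxy-1-methylpyridinium triflate, MgO, PhCF3, 85 °C
Reagents that add atoms: 2-benzyloxy-1-methylpyridinium triflate, C[n+]1ccccc1OCc1ccccc1.[O-]S(=O)(=O)C(F)(F)F
Why: Neutral benzyl transfer from the thermally ionising 2-benzyloxypyridinium salt etherifies the hindered neopentyl-type alcohol without generating an alkoxide that could add 5-exo to the enoate (oxa-Michael).

Step 5
Reactants: 8 methyl (2E,6S)-6-(benzyloxy)-3,7,7-trimethylnona-2,8-dienoate
Product: 10 methyl (2E,6S)-6-(benzyloxy)-9-hydroxy-3,7,7-trimethylnon-2-enoate, via alkylborane 9 (not isolated)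
Conditions: 9-BBN, THF, 0 °C → rt; then aq. NaOAc, 30% H2O2, 0 °C → rt
Reagents that add atoms: hydrogen peroxide, OO
Why: Brown hydroboration–oxidation, in which 9-BBN adds anti-Markovnikov to the monosubstituted vinyl group only (the trisubstituted conjugated alkene and the ester do not react at room temperature) and buffered oxidation of borane 9 gives the primary alcohol, keeping the C5 methylene needed later for γ-deprotonation.

Step 6
Reactants: 10 methyl (2E,6S)-6-(benzyloxy)-9-hydroxy-3,7,7-trimethylnon-2-enoate
Product: 11 methyl (2E,6S)-6-(benzyloxy)-3,7,7-trimethyl-9-oxonon-2-enoate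
Conditions: Dess–Martin periodinane, CH2Cl2, rt
Reagents that add atoms: none
Why: Dess–Martin oxidation of the primary alcohol stops at the aldehyde under conditions compatible with the benzyl ether and the enoate.

Step 7
Reactants: 11 methyl (2E,6S)-6-(benzyloxy)-3,7,7-trimethyl-9-oxonon-2-enoate; 12 (triphenylphosphoranylidene)acetaldehyde
Product: 13 methyl (2E,6S,9E)-6-(benzyloxy)-3,7,7-trimethyl-11-oxoundeca-2,9-dienoate
Conditions: 12 (slight excess), PhMe, 80 °C
Reagents that add atoms: none
Why: Wittig olefination with the stabilised formylmethylene ylide should give the E-enal and adds C7 and C8, the lower electrophilicity of the product enal limiting a second homologation.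

Step 8
Reactants: 13 methyl (2E,6S,9E)-6-(benzyloxy)-3,7,7-trimethyl-11-oxoundeca-2,9-dienoate
Product: 14 methyl (2E,6S,8E,10E)-6-(benzyloxy)-11-[(tert-butyldimethylsilyl)oxy]-3,7,7-trimethylundeca-2,8,10-trienoate
Conditions: TBSOTf, Et3N, CH2Cl2, −78 → 0 °C; Et3N-deactivated silica
Reagents that add atoms: tert-butyldimethylsilyl triflate, CC(C)(C)[Si](C)(C)OS(=O)(=O)C(F)(F)F
Why: Soft enolisation (silyl dienol ether formation) by O-silylation of the enal and γ-deprotonation at C5 gives the 1-silyloxy-1,3-diene, the extended s-trans oxocarbenium ion favouring the 1E enol ether and the tert-alkyl substituent at C5 enforcing the 3E alkene, while the much less basic enoate ester is not silylated.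

Step 9
Reactants: 14 methyl (2E,6S,8E,10E)-6-(benzyloxy)-11-[(tert-butyldimethylsilyl)oxy]-3,7,7-trimethylundeca-2,8,10-trienoate
Product: 15 methyl 3β-(benzyloxy)-8β-[(tert-butyldimethylsilyl)oxy]-12,13,14,15,16,17-hexanorlabd-6-en-11-oate (trans-fused cycloadduct)
Conditions: PhMe (0.01 M), BHT, Et3N (cat.), sealed tube, 190 °C
Reagents that add atoms: none
Why: Thermal, concerted but asynchronous [4πs+2πs] cycloaddition in which the (E,E)-1-silyloxydiene (C5–C8, HOMO raised by the C8 oxygen, largest coefficient at C5) adds across the E-enoate (C9=C10, largest LUMO coefficient at C10), C5–C10 forming ahead of C8–C9; the closest known reaction type is the type 1 intramolecular Diels–Alder reaction of 2,8,10-undecatrienoates (1,7,9-decatrienes) carrying a 1-oxygenated diene. Ring B closes as the cyclohexene of the [4+2] addition (both new bonds lie in it), and ring A closes as the six-membered ring of the four-carbon tether C1–C4 through the C5–C10 bond alone (fused mode), its chair-like folding being favoured by the C4 gem-dimethyl group, which also leaves the diene without any hydrogen able to undergo a 1,5-shift. C9 and C10 are set relative to each other by the E geometry of the enoate (suprafacial addition keeps CO2Me and the C10 methyl cis), C8 by the 1E enol ether geometry together with the ester-endo orientation (OTBS cis to CO2Me, a centre that is erased later), and C5 relative to C10 by the ester-endo, tether-anti transition state, which gives the trans ring fusion. The absolute sense is relayed from C3: of the two endo transition states the one that keeps the benzyloxy group equatorial on the chair-like tether is preferred, placing 3-OBn cis to the C10 methyl. The step therefore needs endo over exo selectivity and diene-face selectivity, secured by the E,E,E triene geometry, the secondary-orbital preference of the ester and the resident 6S centre, while the crowding of a quaternary carbon formed next to C4 is overcome by temperature, which the TBS dienol ether should tolerate with base and radical inhibitor present.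

Step 10
Reactants: 15 methyl 3β-(benzyloxy)-8β-[(tert-butyldimethylsilyl)oxy]-12,13,14,15,16,17-hexanorlabd-6-en-11-oate
Product: 16 3β-(benzyloxy)-8β-[(tert-butyldimethylsilyl)oxy]-12,13,14,15,16,17-hexanorlabd-6-en-11-ol
Conditions: LiAlH4, Et2O, 0 °C; Fieser work-up
Reagents that add atoms: none
Why: Lithium aluminium hydride reduction of the hindered neopentyl-type ester gives the primary alcohol, the silyl ether, the benzyl ether and the isolated ring alkene being inert to hydride.

Step 11
Reactants: 16 3β-(benzyloxy)-8β-[(tert-butyldimethylsilyl)oxy]-12,13,14,15,16,17-hexanorlabd-6-en-11-ol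
Product: 17 3β-(benzyloxy)-8β-[(tert-butyldimethylsilyl)oxy]-12,13,14,15,16,17-hexanorlabd-6-en-11-al
Conditions: Dess–Martin periodinane, CH2Cl2, rt
Reagents that add atoms: none
Why: Dess–Martin oxidation gives the β-silyloxy aldehyde without base, so neither β-elimination of silanol nor epimerisation at C9 (whose equatorial formyl group is in any case the stable arrangement) is expected.

Step 12
Reactants: 17 3β-(benzyloxy)-8β-[(tert-butyldimethylsilyl)oxy]-12,13,14,15,16,17-hexanorlabd-6-en-11-al; 18 dimethyl (2-oxopropyl)phosphonate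
Product: 19 (11E)-3β-(benzyloxy)-8β-[(tert-butyldimethylsilyl)oxy]-14,15,17-trinorlabda-6,11-dien-13-one
Conditions: 18, LiCl, i-Pr2NEt, MeCN, rt
Reagents that add atoms: none
Why: Horner–Wadsworth–Emmons olefination under Masamune–Roush conditions uses a small lithium-chelated β-ketophosphonate anion formed with a weak amine base, which spares the epimerisable β-silyloxy aldehyde and should give the E-enone, adding C12, C13 and C16.

Step 13
Reactants: 19 (11E)-3β-(benzyloxy)-8β-[(tert-butyldimethylsilyl)oxy]-14,15,17-trinorlabda-6,11-dien-13-one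
Product: 20 3β-hydroxy-8β-[(tert-butyldimethylsilyl)oxy]-14,15,17-trinorlabdan-13-one
Conditions: H2 (3 atm), Pd(OH)2/C, EtOAc, rt
Reagents that add atoms: none
Why: Heterogeneous catalytic hydrogenation saturates the conjugated C11=C12 bond and the cis-disubstituted C6=C7 bond and hydrogenolyses the benzyl ether in one operation, creating no stereocentre and leaving the ketone and the TBS ether intact in ethyl acetate.

Step 14
Reactants: 20 3β-hydroxy-8β-[(tert-butyldimethylsilyl)oxy]-14,15,17-trinorlabdan-13-one
Product: 21 3β-acetoxy-8β-[(tert-butyldimethylsilyl)oxy]-14,15,17-trinorlabdan-13-one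
Conditions: Ac2O, pyridine, DMAP (cat.), CH2Cl2, rt
Reagents that add atoms: acetic anhydride, CC(=O)OC(C)=O
Why: DMAP-catalysed acetylation (nucleophilic acyl transfer) of the equatorial 3β-hydroxyl installs the acetate of the target once no hydride step remains.

Step 15
Reactants: 21 3β-acetoxy-8β-[(tert-butyldimethylsilyl)oxy]-14,15,17-trinorlabdan-13-one; 22 allyl (diethoxyphosphoryl)acetate
Product: 23 allyl (13E)-3β-acetoxy-8β-[(tert-butyldimethylsilyl)oxy]-17-norlabd-13-en-15-oate
Conditions: 22, NaH, THF, 0 → 50 °C
Reagents that add atoms: none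
Why: Horner–Wadsworth–Emmons olefination of the methyl ketone leaves the acetate and silyl ether untouched and should place the ester trans to the larger C12 chain (13E major, any 13Z isomer to be removed by chromatography), the allyl ester being chosen so that the acid can later be freed without hydrolysing the acetate.

Step 16
Reactants: 23 allyl (13E)-3β-acetoxy-8β-[(tert-butyldimethylsilyl)oxy]-17-norlabd-13-en-15-oate
Product: 24 allyl (13E)-3β-acetoxy-8β-hydroxy-17-norlabd-13-en-15-oate
Conditions: 48% aq. HF, MeCN, rt
Reagents that add atoms: none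
Why: Fluoride-driven desilylation (strong Si–F bond) removes the hindered axial TBS ether under acidic conditions that leave the acetate and the allyl enoate unchanged and exclude base-induced oxa-Michael addition of the 8-hydroxyl to C13.

Step 17
Reactants: 24 allyl (13E)-3β-acetoxy-8β-hydroxy-17-norlabd-13-en-15-oate
Product: 25 allyl (13E)-3β-acetoxy-8-oxo-17-norlabd-13-en-15-oate
Conditions: Dess–Martin periodinane, CH2Cl2, rt
Reagents that add atoms: none
Why: Dess–Martin oxidation of the axial secondary alcohol (helped by relief of its 1,3-diaxial interaction with the C10 methyl) gives the 8-ketone without base, so the equatorial C9 side chain, also the thermodynamically preferred epimer, is retained.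

Step 18
Reactants: 25 allyl (13E)-3β-acetoxy-8-oxo-17-norlabd-13-en-15-oate
Product: 26 allyl (13E)-3β-acetoxylabda-8(17),13-dien-15-oate
Conditions: Zn, CH2Br2, TiCl4 (pre-formed in THF), CH2Cl2, 0 °C → rt
Reagents that add atoms: dibromomethane, BrCBr
Why: Takai–Lombardo methylenation uses a non-basic, oxophilic Zn/Ti methylene reagent that converts hindered, enolisable ketones into 1,1-disubstituted alkenes and is chemoselective for the ketone over the acetate and the allyl enoate, so C17 is introduced without epimerisation at C9.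

Step 19
Reactants: 26 allyl (13E)-3β-acetoxylabda-8(17),13-dien-15-oate
Product: 27 (13E)-3β-acetoxylabda-8(17),13-dien-15-oic acid
Conditions: Pd(PPh3)4 (5 mol %), morpholine, THF, rt; dilute citric acid work-up
Reagents that add atoms: none
Why: Tsuji–Trost deallylation, in which Pd(0) ionises the allyl ester to a π-allyl complex that is trapped by morpholine, releases the carboxylic acid under neutral conditions that leave the acetate, the exocyclic alkene and the 13E enoate intact.

**Compound list**
1 | [2-(1,3-dioxolan-2-yl)ethyl]magnesium bromide | Br[Mg]CCC1OCCO1 | starting material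
2 | methyl but-2-ynoate | CC#CC(=O)OC | starting material
3 | alkenylcopper adduct, methyl (2Z)-2-cuprio-5-(1,3-dioxolan-2-yl)-3-methylpent-2-enoate | COC(=O)/C([Cu])=C(\C)CCC1OCCO1 | intermediate (not isolated)
4 | methyl (2E)-5-(1,3-dioxolan-2-yl)-3-methylpent-2-enoate | COC(=O)/C=C(\C)CCC1OCCO1 | intermediate
5 | methyl (2E)-3-methyl-6-oxohex-2-enoate | COC(=O)/C=C(\C)CCC=O | intermediate
6 | 3-methylbuta-1,2-diene | CC(C)=C=C | starting material
7 | methyl (2E,6S)-6-hydroxy-3,7,7-trimethylnona-2,8-dienoate | COC(=O)/C=C(\C)CC[C@H](O)C(C)(C)C=C | intermediate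
8 | methyl (2E,6S)-6-(benzyloxy)-3,7,7-trimethylnona-2,8-dienoate | COC(=O)/C=C(\C)CC[C@H](OCc1ccccc1)C(C)(C)C=C | intermediate
9 | alkylborane, methyl (2E,6S)-6-(benzyloxy)-9-(9-borabicyclo[3.3.1]nonan-9-yl)-3,7,7-trimethylnon-2-enoate | COC(=O)/C=C(\C)CC[C@H](OCc1ccccc1)C(C)(C)CCB1C2CCCC1CCC2 | intermediate (not isolated)
10 | methyl (2E,6S)-6-(benzyloxy)-9-hydroxy-3,7,7-trimethylnon-2-enoate | COC(=O)/C=C(\C)CC[C@H](OCc1ccccc1)C(C)(C)CCO | intermediate
11 | methyl (2E,6S)-6-(benzyloxy)-3,7,7-trimethyl-9-oxonon-2-enoate | COC(=O)/C=C(\C)CC[C@H](OCc1ccccc1)C(C)(C)CC=O | intermediate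
12 | (triphenylphosphoranylidene)acetaldehyde | O=CC=P(c1ccccc1)(c1ccccc1)c1ccccc1 | starting material
13 | methyl (2E,6S,9E)-6-(benzyloxy)-3,7,7-trimethyl-11-oxoundeca-2,9-dienoate | COC(=O)/C=C(\C)CC[C@H](OCc1ccccc1)C(C)(C)C/C=C/C=O | intermediate
14 | methyl (2E,6S,8E,10E)-6-(benzyloxy)-11-[(tert-butyldimethylsilyl)oxy]-3,7,7-trimethylundeca-2,8,10-trienoate | COC(=O)/C=C(\C)CC[C@H](OCc1ccccc1)C(C)(C)/C=C/C=C/O[Si](C)(C)C(C)(C)C | intermediate
15 | methyl 3β-(benzyloxy)-8β-[(tert-butyldimethylsilyl)oxy]-12,13,14,15,16,17-hexanorlabd-6-en-11-oate (labdane numbering; 5α-H, 9α-H, 10β-CH3, CO2Me on C9β) | CC(C)(C)[Si](C)(C)O[C@H]1C=C[C@H]2C(C)(C)[C@@H](OCc3ccccc3)CC[C@]2(C)[C@H]1C(=O)OC | intermediate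
16 | 3β-(benzyloxy)-8β-[(tert-butyldimethylsilyl)oxy]-12,13,14,15,16,17-hexanorlabd-6-en-11-ol | CC(C)(C)[Si](C)(C)O[C@H]1C=C[C@H]2C(C)(C)[C@@H](OCc3ccccc3)CC[C@]2(C)[C@H]1CO | intermediate
17 | 3β-(benzyloxy)-8β-[(tert-butyldimethylsilyl)oxy]-12,13,14,15,16,17-hexanorlabd-6-en-11-al | CC(C)(C)[Si](C)(C)O[C@H]1C=C[C@H]2C(C)(C)[C@@H](OCc3ccccc3)CC[C@]2(C)[C@H]1C=O | intermediate
18 | dimethyl (2-oxopropyl)phosphonate | COP(=O)(CC(C)=O)OC | starting material
19 | (11E)-3β-(benzyloxy)-8β-[(tert-butyldimethylsilyl)oxy]-14,15,17-trinorlabda-6,11-dien-13-one | CC(C)(C)[Si](C)(C)O[C@H]1C=C[C@H]2C(C)(C)[C@@H](OCc3ccccc3)CC[C@]2(C)[C@H]1/C=C/C(C)=O | intermediate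
20 | 3β-hydroxy-8β-[(tert-butyldimethylsilyl)oxy]-14,15,17-trinorlabdan-13-one | CC(C)(C)[Si](C)(C)O[C@H]1CC[C@H]2C(C)(C)[C@@H](O)CC[C@]2(C)[C@H]1CCC(C)=O | intermediate
21 | 3β-acetoxy-8β-[(tert-butyldimethylsilyl)oxy]-14,15,17-trinorlabdan-13-one | CC(C)(C)[Si](C)(C)O[C@H]1CC[C@H]2C(C)(C)[C@@H](OC(C)=O)CC[C@]2(C)[C@H]1CCC(C)=O | intermediate
22 | allyl (diethoxyphosphoryl)acetate | C=CCOC(=O)CP(=O)(OCC)OCC | starting material
23 | allyl (13E)-3β-acetoxy-8β-[(tert-butyldimethylsilyl)oxy]-17-norlabd-13-en-15-oate | CC(C)(C)[Si](C)(C)O[C@H]1CC[C@H]2C(C)(C)[C@@H](OC(C)=O)CC[C@]2(C)[C@H]1CC/C(C)=C/C(=O)OCC=C | intermediate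
24 | allyl (13E)-3β-acetoxy-8β-hydroxy-17-norlabd-13-en-15-oate | O[C@H]1CC[C@H]2C(C)(C)[C@@H](OC(C)=O)CC[C@]2(C)[C@H]1CC/C(C)=C/C(=O)OCC=C | intermediate
25 | allyl (13E)-3β-acetoxy-8-oxo-17-norlabd-13-en-15-oate | O=C1CC[C@H]2C(C)(C)[C@@H](OC(C)=O)CC[C@]2(C)[C@H]1CC/C(C)=C/C(=O)OCC=C | intermediate
26 | allyl (13E)-3β-acetoxylabda-8(17),13-dien-15-oate | C=C1CC[C@H]2C(C)(C)[C@@H](OC(C)=O)CC[C@]2(C)[C@H]1CC/C(C)=C/C(=O)OCC=C | intermediate
27 | (13E)-3β-acetoxylabda-8(17),13-dien-15-oic acid, (3S,5R,9S,10R) | C=C1CC[C@H]2C(C)(C)[C@@H](OC(C)=O)CC[C@]2(C)[C@H]1CC/C(C)=C/C(=O)O | target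

**Step count and risks**
Total: 19 steps. Longest linear sequence: 19 steps (fully linear from 1 and 2).

Most likely to fail, riskiest first:

1. Step 9. The cycloaddition may stall because the C5–C10 bond joins a neopentyl diene terminus to a β,β-disubstituted enoate. At the temperature then required, endo/exo selectivity (trans versus cis fusion) and diene-face selectivity may erode, or the dienol ether may be lost. The fallback raises the dienophile to the aldehyde oxidation level. Setting out from 14, DIBAL-H (CH2Cl2, −78 °C) should reduce the ester without touching the silyl dienol ether and give the allylic alcohol (2E,6S,8E,10E)-6-(benzyloxy)-11-[(tert-butyldimethylsilyl)oxy]-3,7,7-trimethylundeca-2,8,10-trien-1-ol F1. MnO2 (CH2Cl2, rt) should then give the enal (2E,6S,8E,10E)-6-(benzyloxy)-11-[(tert-butyldimethylsilyl)oxy]-3,7,7-trimethylundeca-2,8,10-trienal F2. This far more electrophilic and more endo-selective dienophile should cyclise near 110 °C in toluene (BHT) and give aldehyde 17 directly, where the route is rejoined with steps 10 and 11 no longer needed.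

2. Step 12. The hindered, epimerisable β-silyloxy aldehyde may fail to condense with the phosphonate anion, or may lose silanol by β-elimination on prolonged exposure to base. The fallback replaces the olefination by an aldol addition and dehydration. From 17, the lithium enolate of acetone (LDA, acetone, THF, −78 °C), a small and reactive nucleophile, should give the β-hydroxy ketone 3β-(benzyloxy)-8β-[(tert-butyldimethylsilyl)oxy]-11-hydroxy-14,15,17-trinorlabd-6-en-13-one F3 as C11 epimers. MsCl/Et3N (CH2Cl2, 0 °C) converts it into the 11-mesylate F4, and DBU eliminates both epimers to the conjugated E-enone 19, where the route continues.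

3. Step 18. Methylenation may remain incomplete because the C8 carbonyl is screened by the C9 side chain and the axial C10 methyl, with titanium enolate formation competing. The fallback builds the alkene in two stages through an epoxide. From 25, Corey–Chaykovsky epoxidation with dimethylsulfonium methylide (Me3S+ I−, KHMDS, THF, −10 °C; the ketone reacts faster than the esters) should give the spiro-epoxide allyl (13E)-3β-acetoxy-8,17-epoxylabd-13-en-15-oate F5 as C8 epimers. Titanocene(III)-mediated deoxygenation (Cp2TiCl2, Zn, THF, rt) converts either epimer into the exocyclic alkene 26, where the route is rejoined.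

**Further compounds**
F1 | step 9 | (2E,6S,8E,10E)-6-(benzyloxy)-11-[(tert-butyldimethylsilyl)oxy]-3,7,7-trimethylundeca-2,8,10-trien-1-ol | OC/C=C(\C)CC[C@H](OCc1ccccc1)C(C)(C)/C=C/C=C/O[Si](C)(C)C(C)(C)C
F2 | step 9 | (2E,6S,8E,10E)-6-(benzyloxy)-11-[(tert-butyldimethylsilyl)oxy]-3,7,7-trimethylundeca-2,8,10-trienal | O=C/C=C(\C)CC[C@H](OCc1ccccc1)C(C)(C)/C=C/C=C/O[Si](C)(C)C(C)(C)C
F3 | step 12 | 3β-(benzyloxy)-8β-[(tert-butyldimethylsilyl)oxy]-11-hydroxy-14,15,17-trinorlabd-6-en-13-one (C11 epimers) | CC(C)(C)[Si](C)(C)O[C@H]1C=C[C@H]2C(C)(C)[C@@H](OCc3ccccc3)CC[C@]2(C)[C@H]1C(O)CC(C)=O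
F4 | step 12 | 3β-(benzyloxy)-8β-[(tert-butyldimethylsilyl)oxy]-11-(methanesulfonyloxy)-14,15,17-trinorlabd-6-en-13-one (C11 epimers) | CC(C)(C)[Si](C)(C)O[C@H]1C=C[C@H]2C(C)(C)[C@@H](OCc3ccccc3)CC[C@]2(C)[C@H]1C(OS(C)(=O)=O)CC(C)=O
F5 | step 18 | allyl (13E)-3β-acetoxy-8,17-epoxylabd-13-en-15-oate (C8 epimers) | C1OC12CC[C@H]3C(C)(C)[C@@H](OC(C)=O)CC[C@]3(C)[C@H]2CC/C(C)=C/C(=O)OCC=C
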